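## Structural features

The target is a C30 bis-bicyclic ether. It has two trans-fused oxepane–cyclohexane units: ring A (O5, C6–C10, C4) fused to ring B (C1–C4, C10, C11), and ring D (O20, C15–C19, C21) fused to ring C (C14, C15, C21–C24). The two units are joined only by the C12–C13 ethylene bridge between C11 and C14. Each cyclohexane carries four contiguous stereocentres (C1, C11, C10, C4 and C24, C14, C15, C21). The halves agree at three of them (angular methyl axial, ring oxygen and bridge carbon equatorial) but are epimeric at the acetoxy carbon: the C1 acetate is axial and syn to the C10 methyl, the C24 acetate is equatorial with its methyl axial. Ring A carries a secondary (S)-carbinol at C7 next to the gem-dimethyl ether carbon C6, whereas ring D carries a ketone at the corresponding C18. Fragile groups are the two tertiary acetates (lost by ionisation, or by elimination when β to a carbanion or carbonyl), the α-alkoxy ketone with enolisable C17, and the tertiary ether carbons C6 and C19. The real difficulty lies in the quaternary C10 and C15, each wedged between an oxygenated carbon and the bridge-bearing carbon, in joining two neopentyl-like carbons, and in telling apart two secondary and two tertiary oxygens. The key step exploits the fact that in ring B the methyl-bearing C10 and the bridge-bearing C11 are the β- and α-carbons of the C1 carbonyl of a 3-methylcyclohexenone oxygenated at C4, so C9–C10 and C11–C12 can be made in one operation. Ring C shows the same pattern.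

## Logic of the disconnections

**35 from 34.** Cut: the two C–H bonds across C12=C13 and the O7–CH2Ph bond. C7–OH is the only secondary hydroxyl and must be masked while the tertiary ones are esterified; a benzyl ether falls off in the same hydrogenation that saturates the bridge. Gain: the last step needs no selectivity among hydroxyls. Demand: a crowded disubstituted alkene must be reduced while the C18 ketone and both tertiary acetates are spared.

**34 from 33, 33 from 32, 32 from 31.** Cut: the acyl–O bonds at O1 and O24, the C18 carbonyl (back to a carbinol) and three O–Si bonds. Tertiary acetates β or γ to the coupling carbons would eliminate or be attacked under a basic olefination, and an enolisable ketone would compete with the aldehyde, so both come after the union. Gain: the coupling partners carry only ethers. Demand: oxidation confined to the one secondary carbinol, and acetylation of an axial tertiary hydroxyl without ionising it.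

**31 from 21 and 29.** Cut: C12=C13. It is the only bond between the halves, and cutting it gives two bicycles of equal size that descend from one precursor. Gain: full convergence. Demand: an olefination between two α-branched, neopentyl-like carbons; the alkene geometry is irrelevant.

**21 from 20, 19, 18 and 17.** Cut: O1–Si, the two S=O bonds, O7–CH2Ph and C12–S. Sulfur goes in first because only then is the primary hydroxyl out of the way for benzylation of O7. It is oxidised after the basic benzylation because only the sulfone has acidic α-hydrogens. Gain: 17 needs no protecting group. Demand: substitution at the hindered primary C12 and discrimination of secondary from tertiary hydroxyl.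

**17 from 16, 16 from 15, 15 from 14.** Cut: O5–C6 (ring A), then the epoxide oxygen on C6/C7, then two O–Si bonds. Opening an epoxide at its tertiary carbon by the C4 hydroxyl makes the tertiary ether and leaves the C7 oxygen with the configuration set by a reagent-controlled epoxidation. Gain: ring A and C7 shrink to a 4-methylpent-3-enyl chain. Demand: 7-endo rather than 6-exo opening, and the L-fructose-derived ketone, because the D-series would give the wrong configuration at C7.

**14 from 13.** Cut: C1–CH3. A C1 ketone lets the two epimeric carbinol carbons come from one precursor by opposite modes of addition. Demand: equatorial attack, expected because the axial C10 methyl blocks the axial path.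

**29 from 28 and 27; 27 from 26; 26 from 25.** Cut: two O–Si bonds, the aldehyde back to a carbinol, then the hydride C–H of the C24 methyl and the epoxide oxygen on C24=CH2. C24 needs equatorial oxygen and axial methyl, the opposite of what MeMgBr delivers, so oxygen arrives from a peracid on the equatorial face and the methyl is completed by hydride. Gain: C24 becomes an exocyclic alkene. Demand: facial selectivity of the epoxidation and hydride attack at CH2.

**25 from 24, 23 and 22; 22 from 13.** Cut: O20–C19 (ring D), the epoxide oxygen, two O–Si bonds, then C24=CH2 back to the ketone. Ring D is closed before the peracid and hydride steps, because a peracid would attack the chain alkene first and hydride would open a chain epoxide at the wrong carbon. The C18 configuration is irrelevant since it ends as a carbonyl. Gain: both halves converge on 13. Demand: chemoselective epoxidation of the trisubstituted alkene beside the exocyclic one.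

**13 from 12; 12 from 7, 9 and 10.** Cut: O–Si, then C9–C10 and C11–C12. One conjugate addition with enolate trapping makes the quaternary centre, the bridge carbon and two stereocentres, while the C4 silyloxy group steers the face and later becomes O5 or O20. Gain: a bicyclic problem becomes a monocyclic enone, a C6 Grignard reagent and a one-carbon electrophile. Demand: 1,4-addition at a fully substituted β-carbon anti to the silyloxy group, and clean mono-hydroxymethylation. The descriptors were checked: 7 is S and 12 is 2R,3S,4S, which correspond to C4 S, C10 S, C11 S of 35 (the letter at C11 changes only through CIP priorities).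

**7 from 5 (through 6), 5 from 4, 4 from 3, 3 from 1; 9 from 8.** Cut: C3–CH3 with transposition of the carbonyl, O–Si, and the C–O bond at the α' carbon; C–Mg for 9. Oxygenating 3-methylcyclohexenone directly at C4 would need a γ-dienolate, but kinetic deprotonation occurs at C6 and the methyl group competes under equilibrating conditions. A vinylogous ester is deprotonated cleanly at the α' carbon; MeLi addition and acidic hydrolysis then move the carbonyl so that this carbon becomes C4 next to the new methyl. Gain: the regiochemistry is unambiguous at the same step count. Demand: a resolution to reach the S series.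

## Other disconnections considered

**Alternative 1:** The cut is C4–C10 and C8–C9, with later scission of C4–C8. Ring B and the carbons of ring A are assembled around a 2,2-dimethylfuran-3(2H)-one that already contains O5, C6, C7, C8 and C4. In the forward step, irradiation near 350 nm of the 5-alkenyl furanone A1 would let the excited enone add across the C10=C9 alkene in the straight sense to give cyclobutane photoadduct A2. Cleaving the C4–C8 bond of A2 would then release the seven-membered ring.
- In its favour: quaternary C10, the C4–O5 bond and a C7 carbonyl arrive together. The tertiary ether O5–C6 is present from the start, so the endo/exo question of an epoxide opening never arises. The ring is delivered at the ketone oxidation level; for ring D this is better than the chosen plan, which needs epoxidation, ring closure and oxidation.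
- Against it here: facial selectivity must be relayed from a single centre (C11) in a flexible tether. The C4 hydrogen is introduced only when the cyclobutane is opened, so the ring-fusion configuration rests on a protonation. The rings A/B half would need a later diastereoselective reduction at C7. C1 has to travel as a ketal and still needs both carbinol syntheses.
- Comparison: structurally both plans arrive at a ring B with a C1 carbonyl equivalent and a one-carbon arm at C11. The chosen plan starts from ring B and sets C10 and C11 by an ionic, substrate-controlled addition; the alternative forms ring B itself by a biradical pathway. In step economy A1 needs its own multistep, enantioselective assembly, so the alternative is likely equal for rings C/D and longer for rings A/B.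

**Alternative 2:** The cut is O5–C6 and C10–C11. In the forward step, TMSOTf with 2,6-di-tert-butyl-4-methylpyridine would activate the terminal epoxide of the diepoxy (Z)-allylsilane A3. The internal epoxide oxygen would attack C6, and the allylsilane carbon C11 would open the resulting epoxonium ion at C10 with inversion, giving A4 with rings A and B and an exocyclic methylene at C1.
- In its favour: two rings and four stereocentres (C4, C7, C10, C11) would come from one catalyst-controlled double epoxidation and one cascade. In ring and stereocentre economy this is clearly better than the chosen plan. The C1 methylene of A4 is exactly what the keto half needs for the epoxidation–hydride route to C24; there the alternative is also the better.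
- Against it here: A3 needs a geometrically pure (Z)-allylsilane and a regio- and enantioselective diepoxidation of a polyene. A cationic cascade has several exits (premature trapping, proton loss, exo opening). For the C1 carbinol of rings A/B the methylene must first be cleaved to the ketone, which the chosen plan has directly.
- Comparison: mechanistically a stereoelectronically guided cascade replaces several stepwise, separately correctable reactions, so one high-risk step stands against several moderate ones. Both plans make O5–C6 by acid-activated opening at the tertiary epoxide carbon, so on that issue they are equal.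

**Alternative 3:** The cut excises C17 (bonds C16–C17 and C17–C18), tracing ring D back to the six-membered 2,2-dimethylpyran-3-one A5. In the forward step, TMSCHN2 and BF3·OEt2 would add to the C18 carbonyl of A5, and the C16 methylene would migrate with loss of N2 to give the oxepanone A6.
- In its favour: a six-membered ether closes more easily than a seven-membered one. The less substituted, more electron-rich C16 should migrate in preference to the oxygenated quaternary C19. The product is already the ketone, so for ring D the redox economy is equal to or better than epoxide opening followed by oxidation.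
- Against it here: A5 needs a side chain one carbon shorter at C15, so the two halves would no longer share 13. Its tertiary ether still has to be made, probably by an epoxide opening in which the competing exo mode is five-membered and faster; the regiochemical problem is moved, not removed. Double homologation and epoxide formation are known side paths of diazoalkane insertion. The rings A/B half would need a stereoselective reduction at C7.
- Comparison: structurally it leaves ring C and the C24 problem untouched. Mechanistically a 1,2-shift replaces an SN1-like epoxide opening. In step economy it adds one step per oxepane and saves one oxidation in the keto half: roughly equal for rings C/D, worse for rings A/B.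

Key step: step 6

Assumption (chemistry): Burkholderia cepacia lipase acylates the (R)-alcohol of 3 faster (carbonyl side acting as the large substituent), so the (S)-alcohol 4 is recovered unreacted.

## Steps

**Step 1**
Reactants: 1 3-ethoxycyclohex-2-en-1-one
Product: 3 rac-3-ethoxy-6-hydroxycyclohex-2-en-1-one, via potassium dienolate 2 (not isolated)
Conditions: KN(SiMe3)2, THF, −78 °C; then 2-(phenylsulfonyl)-3-phenyloxaziridine, −78 °C; H2O
Reagents that add atoms: 2-(phenylsulfonyl)-3-phenyloxaziridine, O=S(=O)(c1ccccc1)N1OC1c1ccccc1
Why: Kinetic deprotonation of a vinylogous ester occurs at C6 (the α' carbon), and the cross-conjugated enolate is hydroxylated by electrophilic oxygen transfer from the N-sulfonyloxaziridine (Davis oxidation); the product is racemic.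

**Step 2**
Reactants: 3 rac-3-ethoxy-6-hydroxycyclohex-2-en-1-one
Product: 4 (S)-3-ethoxy-6-hydroxycyclohex-2-en-1-one
Conditions: Burkholderia cepacia lipase (Amano PS), vinyl acetate, t-BuOMe, 30 °C, stopped just past half conversion
Reagents that add atoms: none
Why: Lipase-catalysed irreversible transesterification is a kinetic resolution of cyclic α-hydroxy ketones; the (R)-alcohol should be acylated, and running slightly past half conversion should leave 4 in high enantiomeric purity, separable from the acetate by chromatography.

**Step 3**
Reactants: 4 (S)-3-ethoxy-6-hydroxycyclohex-2-en-1-one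
Product: 5 (S)-6-(tert-butyldimethylsilyloxy)-3-ethoxycyclohex-2-en-1-one
Conditions: TBSCl, imidazole, DMF, 0 °C → rt
Reagents that add atoms: tert-butyldimethylsilyl chloride, C[Si](C)(Cl)C(C)(C)C
Why: Imidazole-promoted silylation of a secondary alcohol; no base strong enough to enolise C6 is present, so the stereocentre should be preserved.

**Step 4**
Reactants: 5 (S)-6-(tert-butyldimethylsilyloxy)-3-ethoxycyclohex-2-en-1-one
Product: 7 (S)-4-(tert-butyldimethylsilyloxy)-3-methylcyclohex-2-en-1-one, via lithium alkoxide 6 (not isolated)
Conditions: MeLi, THF, −78 °C; then 1 M HCl, 0 °C, brief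
Reagents that add atoms: methyllithium, [Li]C; water, O
Why: Stork–Danheiser alkylative carbonyl transposition: 1,2-addition of MeLi to the vinylogous ester carbonyl, then acid ionises the tertiary allylic carbinol and hydrolyses the enol ether, so the old carbonyl carbon becomes the methyl-bearing β-carbon and the silyloxy carbon ends up γ; the stereocentre is untouched and the silyl ether should survive brief cold dilute acid.

**Step 5**
Reactants: 8 5-bromo-2-methylpent-2-ene
Product: 9 (4-methylpent-3-en-1-yl)magnesium bromide
Conditions: Mg turnings, I2 (cat.), THF, rt → 40 °C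
Reagents that add atoms: magnesium, [Mg]
Why: Direct insertion of magnesium into a primary homoallylic bromide (Grignard formation); the possible ring closure–opening of the homoallyl organometallic is degenerate here.

**Step 6**
Reactants: 7 (S)-4-(tert-butyldimethylsilyloxy)-3-methylcyclohex-2-en-1-one; 9 (4-methylpent-3-en-1-yl)magnesium bromide; 10 formaldehyde (monomer, from cracking of paraformaldehyde)
Product: 12 (2R,3S,4S)-4-(tert-butyldimethylsilyloxy)-2-(hydroxymethyl)-3-methyl-3-(4-methylpent-3-en-1-yl)cyclohexan-1-one, via bromomagnesium enolate 11 (not isolated)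
Conditions: CuBr·SMe2 (15 mol %), THF–Me2S, −40 °C, slow addition of 9; then 10 in THF, −78 → −30 °C; H2O
Reagents that add atoms: none
Why: Transmetalation of 9 gives a magnesium organocuprate of monovalent copper, which forms a π-complex with the enone, adds oxidatively at C10 and forms the C9–C10 bond by reductive elimination, leaving the bromomagnesium enolate 11 with its double bond fixed between C1 and C11. Monomeric formaldehyde then reacts with 11 through a closed, magnesium-bridged six-membered transition state to form C11–C12. The closest known reaction type is the copper-catalysed conjugate addition of Grignard reagents to 3-substituted cyclohexenones with aldehyde trapping, as in three-component couplings of 4-silyloxy cycloalkenones. No ring is closed. C10 is under substrate control: the reagent enters axially, anti to the pseudo-axial C4 silyloxy group, so C9 and the C4 oxygen become trans. C11 is set by approach anti to the new C9 chain and, because C11 stays enolisable, by thermodynamics, so the hydroxymethyl group should end up equatorial and trans to C9. The step needs 1,4- over 1,2-selectivity (copper catalysis, slow addition at low temperature), facial selectivity (the bulky silyloxy group) and a regiodefined enolate (secured because the enolate is generated by the addition itself and trapped before it can equilibrate).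

**Step 7**
Reactants: 12 (2R,3S,4S)-4-(tert-butyldimethylsilyloxy)-2-(hydroxymethyl)-3-methyl-3-(4-methylpent-3-en-1-yl)cyclohexan-1-one
Product: 13 (2R,3S,4S)-4-(tert-butyldimethylsilyloxy)-2-[(tert-butyldimethylsilyloxy)methyl]-3-methyl-3-(4-methylpent-3-en-1-yl)cyclohexan-1-one
Conditions: TBSCl, imidazole, CH2Cl2, 0 °C → rt
Reagents that add atoms: tert-butyldimethylsilyl chloride, C[Si](C)(Cl)C(C)(C)C
Why: Imidazole-promoted silylation of the primary alcohol; it removes the free aldol, which could undergo retro-aldol cleavage or dehydration in later basic steps, and gives the common precursor of both halves.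

**Step 8**
Reactants: 13 (2R,3S,4S)-4-(tert-butyldimethylsilyloxy)-2-[(tert-butyldimethylsilyloxy)methyl]-3-methyl-3-(4-methylpent-3-en-1-yl)cyclohexan-1-one
Product: 14 (1R,2R,3S,4S)-4-(tert-butyldimethylsilyloxy)-2-[(tert-butyldimethylsilyloxy)methyl]-1,3-dimethyl-3-(4-methylpent-3-en-1-yl)cyclohexan-1-ol (C1 hydroxyl axial, syn to the C10 methyl)
Conditions: MeMgBr (3 equiv), Et2O–THF, −78 → 0 °C; H2O
Reagents that add atoms: methylmagnesium bromide, C[Mg]Br
Why: Grignard 1,2-addition; the axial trajectory is blocked by the axial C10 methyl (1,3-diaxial), so attack should come along the equatorial direction and give the axial hydroxyl and equatorial methyl, that is (R)-C1.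

**Step 9**
Reactants: 14 (1R,2R,3S,4S)-4-(tert-butyldimethylsilyloxy)-2-[(tert-butyldimethylsilyloxy)methyl]-1,3-dimethyl-3-(4-methylpent-3-en-1-yl)cyclohexan-1-ol
Product: 15 (1R,2R,3S,4S)-2-(hydroxymethyl)-1,3-dimethyl-3-(4-methylpent-3-en-1-yl)cyclohexane-1,4-diol
Conditions: Bu4NF, THF, rt → 50 °C
Reagents that add atoms: none
Why: Fluoride-mediated cleavage of both silyl ethers; it is done before the epoxidation so that the hindered C4 ether can be forced without an epoxide present.

**Step 10**
Reactants: 15 (1R,2R,3S,4S)-2-(hydroxymethyl)-1,3-dimethyl-3-(4-methylpent-3-en-1-yl)cyclohexane-1,4-diol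
Product: 16 (1R,2R,3S,4S)-3-{2-[(2S)-3,3-dimethyloxiran-2-yl]ethyl}-2-(hydroxymethyl)-1,3-dimethylcyclohexane-1,4-diol
Conditions: 1,2:4,5-di-O-isopropylidene-β-L-erythro-2,3-hexodiulo-2,6-pyranose (30 mol %), KHSO5 (as 2KHSO5·KHSO4·K2SO4), K2CO3, Bu4NHSO4 (cat.), MeCN–(MeO)2CH2 / aq. Na2B4O7 buffer, 0 °C
Reagents that add atoms: potassium peroxymonosulfate, [K+].[O-]S(=O)(=O)OO
Why: Shi epoxidation: the chiral dioxirane formed in situ transfers oxygen through a spiro transition state; the L-fructose-derived ketone should give the (S)-epoxide at C7 (the D-enantiomer gives R), the remote ring centres exert no influence, and free hydroxyls are tolerated at pH about 10.5.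

**Step 11**
Reactants: 16 (1R,2R,3S,4S)-3-{2-[(2S)-3,3-dimethyloxiran-2-yl]ethyl}-2-(hydroxymethyl)-1,3-dimethylcyclohexane-1,4-diol
Product: 17 rings A/B triol (target numbering 1R,4S,7S,10S,11R; trans-fused 6,6-dimethyloxepane; free hydroxyls at C1, C7 and C12)
Conditions: (1S)-(+)-camphor-10-sulfonic acid (20 mol %), CH2Cl2, 0 °C
Reagents that add atoms: none
Why: Acid-promoted 7-endo-tet epoxide opening: protonation develops positive charge at the tertiary C6, which the C4 hydroxyl attacks with breaking of the C6–O bond; C7 keeps its oxygen and its (S) configuration, and the trans ring fusion follows from the anti relation of O5 and C9 set in step 6.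

**Step 12**
Reactants: 17 rings A/B triol
Product: 18 rings A/B diol with C12–S-(1-phenyl-1H-tetrazol-5-yl) sulfide
Conditions: 1-phenyl-1H-tetrazole-5-thiol, PPh3, DIAD, THF, 0 °C → rt
Reagents that add atoms: 1-phenyl-1H-tetrazole-5-thiol, SC1=NN=NN1c1ccccc1
Why: Mitsunobu thioetherification; the acidic heteroaryl thiol is an excellent pronucleophile and only the primary alcohol should be activated, the neopentyl-type secondary and the tertiary alcohol being much slower.

**Step 13**
Reactants: 18 rings A/B diol with C12 tetrazolyl sulfide
Product: 19 C7 benzyl ether of 18 (C1 hydroxyl free)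
Conditions: NaH, BnBr, Bu4NI (cat.), THF–DMF, 0 °C → rt
Reagents that add atoms: benzyl bromide, BrCc1ccccc1
Why: Williamson etherification; the secondary alkoxide should react while the axial tertiary one is too hindered, and at the sulfide oxidation level there is no acidic C–H next to sulfur.

**Step 14**
Reactants: 19 C7 benzyl ether sulfide
Product: 20 C12 (1-phenyl-1H-tetrazol-5-yl) sulfone with C7 benzyl ether and free C1 hydroxyl
Conditions: (NH4)6Mo7O24·4H2O (20 mol %), 30% H2O2, EtOH, 0 °C → rt
Reagents that add atoms: hydrogen peroxide, OO
Why: Molybdate-catalysed peroxide oxidation of the sulfide through the sulfoxide to the sulfone; ethers and the tertiary alcohol are inert and the molecule contains no alkene.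

**Step 15**
Reactants: 20 C12 tetrazolyl sulfone
Product: 21 C1 triethylsilyl ether of 20 (rings A/B sulfone)
Conditions: TESOTf, 2,6-lutidine, CH2Cl2, −40 → 0 °C
Reagents that add atoms: triethylsilyl trifluoromethanesulfonate, CC[Si](CC)(CC)OS(=O)(=O)C(F)(F)F
Why: A silyl triflate with a hindered pyridine base silylates even the axial tertiary alcohol; masking it prevents its alkoxide from attacking the tetrazole ring during the olefination.

**Step 16**
Reactants: 13 (2R,3S,4S)-4-(tert-butyldimethylsilyloxy)-2-[(tert-butyldimethylsilyloxy)methyl]-3-methyl-3-(4-methylpent-3-en-1-yl)cyclohexan-1-one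
Product: 22 exocyclic alkene of 13 (C24=CH2; silyl ethers, chain and ring stereocentres unchanged)
Conditions: Ph3PCH3Br, KOtBu, toluene, rt → 70 °C
Reagents that add atoms: methyltriphenylphosphonium bromide, C[P+](c1ccccc1)(c1ccccc1)c1ccccc1.[Br-]
Why: Wittig methylenation; the β-silyloxy group is a poor leaving group, and any enolisation at C14 is harmless because the equatorial configuration is the thermodynamic one.

**Step 17**
Reactants: 22 exocyclic alkene, bis-silyl ether
Product: 23 diol of 22 (free hydroxyls at C21 and C13; both alkenes intact)
Conditions: Bu4NF, THF, rt → 50 °C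
Reagents that add atoms: none
Why: Fluoride-mediated cleavage of both silyl ethers, again before the epoxide is installed.

**Step 18**
Reactants: 23 diene diol
Product: 24 epoxy diol ((R)-epoxide on the side chain at C18/C19; C24=CH2 intact)
Conditions: 1,2:4,5-di-O-isopropylidene-β-D-erythro-2,3-hexodiulo-2,6-pyranose (30 mol %), KHSO5 (as 2KHSO5·KHSO4·K2SO4, 1.2 equiv), K2CO3, Bu4NHSO4 (cat.), MeCN–(MeO)2CH2 / aq. Na2B4O7 buffer, 0 °C
Reagents that add atoms: potassium peroxymonosulfate, [K+].[O-]S(=O)(=O)OO
Why: Shi epoxidation; the electron-rich trisubstituted alkene should react much faster than the hindered 1,1-disubstituted exocyclic one, a poor substrate for this dioxirane; the D-fructose-derived ketone should give the (R)-epoxide so that a single diastereomer is handled, although C18 later becomes a carbonyl.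

**Step 19**
Reactants: 24 epoxy diol
Product: 25 rings C/D diol (trans-fused 2,2-dimethyloxepane with (R)-C18 hydroxyl, C13 hydroxyl, C24=CH2)
Conditions: (1S)-(+)-camphor-10-sulfonic acid (20 mol %), CH2Cl2, 0 °C
Reagents that add atoms: none
Why: The same acid-promoted 7-endo-tet opening at the tertiary carbon (here C19) as in step 11; catalytic acid at 0 °C should leave the exocyclic alkene in place.

**Step 20**
Reactants: 25 rings C/D diol with C24=CH2
Product: 26 spiro-epoxide ((S)-C24, epoxide oxygen equatorial)
Conditions: mCPBA, NaHCO3, CH2Cl2, 0 °C
Reagents that add atoms: 3-chloroperbenzoic acid, OOC(=O)c1cccc(Cl)c1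
Why: Prilezhaev epoxidation; the peracid should approach the exocyclic alkene from the equatorial face, away from the axial C15 methyl, placing the epoxide oxygen equatorial on C24.

**Step 21**
Reactants: 26 spiro-epoxide
Product: 27 rings C/D triol ((S)-C24 tertiary hydroxyl equatorial with axial methyl; (R)-C18 hydroxyl; C13 hydroxyl)
Conditions: LiAlH4, THF, 0 °C → reflux; H2O, aq. NaOH
Reagents that add atoms: none
Why: Hydride opens the spiro-epoxide by SN2 attack at its unsubstituted CH2, so the C24–O bond is kept: equatorial hydroxyl, axial methyl, (S)-C24, the epimer of what Grignard addition gives.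

**Step 22**
Reactants: 27 rings C/D triol
Product: 28 rings C/D aldehyde (C13 formyl; C18 and C24 hydroxyls free)
Conditions: TEMPO (10 mol %), PhI(OAc)2, CH2Cl2, rt
Reagents that add atoms: none
Why: Oxoammonium (TEMPO) oxidation is selective for the primary alcohol over the hindered secondary and the tertiary one and stops at the aldehyde.

**Step 23**
Reactants: 28 rings C/D aldehyde diol
Product: 29 rings C/D aldehyde with C18 and C24 triethylsilyl ethers
Conditions: TESOTf, 2,6-lutidine, CH2Cl2, −78 → 0 °C
Reagents that add atoms: triethylsilyl trifluoromethanesulfonate, CC[Si](CC)(CC)OS(=O)(=O)C(F)(F)F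
Why: Silyl triflate silylation of the secondary and tertiary alcohols; the resulting β-silyloxy aldehyde has no leaving group good enough for elimination under the basic coupling.

**Step 24**
Reactants: 21 rings A/B sulfone; 29 rings C/D aldehyde
Product: 31 (E)-C12=C13 alkene carrying C7 benzyl ether and C1, C18, C24 triethylsilyl ethers, via potassium alkoxide adduct 30 (not isolated)
Conditions: KN(SiMe3)2, THF, −78 °C, 30 min; then 29, −78 °C → rt; H2O
Reagents that add atoms: none
Why: Julia–Kocienski olefination: the metalated sulfone adds to the aldehyde, the alkoxide attacks the tetrazole carbon (Smiles rearrangement) and loss of SO2 and the tetrazolyl oxide gives the alkene, expected mainly E with the potassium counter-ion; the geometry is of no consequence because the alkene is hydrogenated.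

**Step 25**
Reactants: 31 (E)-alkene tris-silyl ether
Product: 32 triol (C1 and C24 tertiary hydroxyls, (R)-C18 hydroxyl; C7 benzyl ether; C12=C13)
Conditions: HF·pyridine, pyridine, THF, 0 °C → rt
Reagents that add atoms: none
Why: Buffered fluoride cleaves the three triethylsilyl ethers; the benzyl ether, the ring ethers and the alkene are inert.

**Step 26**
Reactants: 32 triol
Product: 33 C18 ketone with free C1 and C24 hydroxyls (C7 benzyl ether; C12=C13)
Conditions: Dess–Martin periodinane, NaHCO3, CH2Cl2, rt
Reagents that add atoms: none
Why: Dess–Martin oxidation of the only secondary alcohol; tertiary alcohols cannot be oxidised.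

**Step 27**
Reactants: 33 keto diol
Product: 34 C1, C24 diacetate (C18 ketone; C7 benzyl ether; C12=C13)
Conditions: Ac2O, Sc(OTf)3 (5 mol %), MeCN, −20 °C
Reagents that add atoms: acetic anhydride, CC(=O)OC(C)=O
Why: Lewis-acid-catalysed acylation with the anhydride esterifies hindered tertiary alcohols at low temperature, where ionisation of the carbinols should be slow; C7 is protected as its benzyl ether and the ketone should not form an enol acetate under these conditions.

**Step 28**
Reactants: 34 diacetate benzyl ether alkene
Product: 35 CNP0298533.1 (target)
Conditions: H2 (1–4 atm), 10% Pd/C, EtOAc, rt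
Reagents that add atoms: none
Why: Heterogeneous hydrogenation saturates the C12=C13 alkene and hydrogenolyses the benzyl ether in one operation; ketone, tertiary acetates and ethers are inert and no stereocentre is created.

## Compound list

1 | 3-ethoxycyclohex-2-en-1-one | CCOC1=CC(=O)CCC1 | starting material
2 | potassium 5-ethoxycyclohexa-1,5-dien-1-olate (cross-conjugated dienolate of 1) | CCOC1=CC(O[K])=CCC1 | intermediate
3 | rac-3-ethoxy-6-hydroxycyclohex-2-en-1-one | CCOC1=CC(=O)C(O)CC1 | intermediate
4 | (S)-3-ethoxy-6-hydroxycyclohex-2-en-1-one | CCOC1=CC(=O)[C@@H](O)CC1 | intermediate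
5 | (S)-6-(tert-butyldimethylsilyloxy)-3-ethoxycyclohex-2-en-1-one | CCOC1=CC(=O)[C@@H](O[Si](C)(C)C(C)(C)C)CC1 | intermediate
6 | lithium (6S)-6-(tert-butyldimethylsilyloxy)-3-ethoxy-1-methylcyclohex-2-en-1-olate (either configuration at the carbinol carbon) | CCOC1=CC(C)(O[Li])[C@@H](O[Si](C)(C)C(C)(C)C)CC1 | intermediate
7 | (S)-4-(tert-butyldimethylsilyloxy)-3-methylcyclohex-2-en-1-one | CC1=CC(=O)CC[C@@H]1O[Si](C)(C)C(C)(C)C | intermediate
8 | 5-bromo-2-methylpent-2-ene | CC(C)=CCCBr | starting material
9 | (4-methylpent-3-en-1-yl)magnesium bromide | CC(C)=CCC[Mg]Br | intermediate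
10 | formaldehyde (monomer, from paraformaldehyde) | C=O | starting material
11 | bromomagnesium (3S,4S)-4-(tert-butyldimethylsilyloxy)-3-methyl-3-(4-methylpent-3-en-1-yl)cyclohex-1-en-1-olate | Br[Mg]OC1=C[C@](C)(CCC=C(C)C)[C@@H](O[Si](C)(C)C(C)(C)C)CC1 | intermediate
12 | (2R,3S,4S)-4-(tert-butyldimethylsilyloxy)-2-(hydroxymethyl)-3-methyl-3-(4-methylpent-3-en-1-yl)cyclohexan-1-one | O=C1CC[C@H](O[Si](C)(C)C(C)(C)C)[C@@](C)(CCC=C(C)C)[C@@H]1CO | intermediate
13 | (2R,3S,4S)-4-(tert-butyldimethylsilyloxy)-2-[(tert-butyldimethylsilyloxy)methyl]-3-methyl-3-(4-methylpent-3-en-1-yl)cyclohexan-1-one | O=C1CC[C@H](O[Si](C)(C)C(C)(C)C)[C@@](C)(CCC=C(C)C)[C@@H]1CO[Si](C)(C)C(C)(C)C | intermediate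
14 | (1R,2R,3S,4S)-4-(tert-butyldimethylsilyloxy)-2-[(tert-butyldimethylsilyloxy)methyl]-1,3-dimethyl-3-(4-methylpent-3-en-1-yl)cyclohexan-1-ol | C[C@@]1(O)CC[C@H](O[Si](C)(C)C(C)(C)C)[C@@](C)(CCC=C(C)C)[C@@H]1CO[Si](C)(C)C(C)(C)C | intermediate
15 | (1R,2R,3S,4S)-2-(hydroxymethyl)-1,3-dimethyl-3-(4-methylpent-3-en-1-yl)cyclohexane-1,4-diol | C[C@@]1(O)CC[C@H](O)[C@@](C)(CCC=C(C)C)[C@@H]1CO | intermediate
16 | (1R,2R,3S,4S)-3-{2-[(2S)-3,3-dimethyloxiran-2-yl]ethyl}-2-(hydroxymethyl)-1,3-dimethylcyclohexane-1,4-diol | C[C@@]1(O)CC[C@H](O)[C@@](C)(CC[C@@H]2OC2(C)C)[C@@H]1CO | intermediate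
17 | rings A/B triol (1R,4S,7S,10S,11R in target numbering; hydroxyls at C1, C7, C12) | C[C@@]1(O)CC[C@@H]2OC(C)(C)[C@@H](O)CC[C@@]2(C)[C@@H]1CO | intermediate
18 | rings A/B diol, C12 (1-phenyl-1H-tetrazol-5-yl) sulfide | C[C@@]1(O)CC[C@@H]2OC(C)(C)[C@@H](O)CC[C@@]2(C)[C@@H]1CSC1=NN=NN1c1ccccc1 | intermediate
19 | C7 benzyl ether of 18 | C[C@@]1(O)CC[C@@H]2OC(C)(C)[C@@H](OCc3ccccc3)CC[C@@]2(C)[C@@H]1CSC1=NN=NN1c1ccccc1 | intermediate
20 | C12 (1-phenyl-1H-tetrazol-5-yl) sulfone, C7 benzyl ether, C1 hydroxyl | C[C@@]1(O)CC[C@@H]2OC(C)(C)[C@@H](OCc3ccccc3)CC[C@@]2(C)[C@@H]1CS(=O)(=O)C1=NN=NN1c1ccccc1 | intermediate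
21 | C1 triethylsilyl ether of 20 (rings A/B sulfone) | CC[Si](CC)(CC)O[C@]1(C)CC[C@@H]2OC(C)(C)[C@@H](OCc3ccccc3)CC[C@@]2(C)[C@@H]1CS(=O)(=O)C1=NN=NN1c1ccccc1 | intermediate
22 | exocyclic alkene of 13 (C24=CH2, both silyl ethers) | C=C1CC[C@H](O[Si](C)(C)C(C)(C)C)[C@@](C)(CCC=C(C)C)[C@@H]1CO[Si](C)(C)C(C)(C)C | intermediate
23 | diene diol (C21 and C13 hydroxyls, C24=CH2) | C=C1CC[C@H](O)[C@@](C)(CCC=C(C)C)[C@@H]1CO | intermediate
24 | epoxy diol ((R)-3,3-dimethyloxiran-2-yl at C18, C24=CH2) | C=C1CC[C@H](O)[C@@](C)(CC[C@H]2OC2(C)C)[C@@H]1CO | intermediate
25 | rings C/D diol ((R)-C18 hydroxyl, C13 hydroxyl, C24=CH2) | C=C1CC[C@@H]2OC(C)(C)[C@H](O)CC[C@@]2(C)[C@@H]1CO | intermediate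
26 | rings C/D spiro-epoxide ((S)-C24, oxygen equatorial) | C1O[C@]12CC[C@@H]3OC(C)(C)[C@H](O)CC[C@@]3(C)[C@@H]2CO | intermediate
27 | rings C/D triol ((S)-C24 hydroxyl equatorial, (R)-C18 hydroxyl, C13 hydroxyl) | C[C@]1(O)CC[C@@H]2OC(C)(C)[C@H](O)CC[C@@]2(C)[C@@H]1CO | intermediate
28 | rings C/D aldehyde (C13 formyl, C18 and C24 hydroxyls) | C[C@]1(O)CC[C@@H]2OC(C)(C)[C@H](O)CC[C@@]2(C)[C@@H]1C=O | intermediate
29 | rings C/D aldehyde, C18 and C24 triethylsilyl ethers | CC[Si](CC)(CC)O[C@@]1(C)CC[C@@H]2OC(C)(C)[C@H](O[Si](CC)(CC)CC)CC[C@@]2(C)[C@@H]1C=O | intermediate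
30 | potassium alkoxide of the β-hydroxy sulfone adduct (C12 sulfonyl, C13 alkoxide; mixture at C12 and C13) | CC[Si](CC)(CC)O[C@]1(C)CC[C@@H]2OC(C)(C)[C@@H](OCc3ccccc3)CC[C@@]2(C)[C@@H]1C(S(=O)(=O)C1=NN=NN1c1ccccc1)C(O[K])[C@H]1[C@]2(C)CC[C@@H](O[Si](CC)(CC)CC)C(C)(C)O[C@H]2CC[C@]1(C)O[Si](CC)(CC)CC | intermediate
31 | (E)-C12=C13 alkene, C7 benzyl ether, C1/C18/C24 triethylsilyl ethers | CC[Si](CC)(CC)O[C@]1(C)CC[C@@H]2OC(C)(C)[C@@H](OCc3ccccc3)CC[C@@]2(C)[C@@H]1/C=C/[C@H]1[C@]2(C)CC[C@@H](O[Si](CC)(CC)CC)C(C)(C)O[C@H]2CC[C@]1(C)O[Si](CC)(CC)CC | intermediate
32 | triol (C1, C24 tertiary and (R)-C18 secondary hydroxyls), C7 benzyl ether, C12=C13 | O[C@]1(C)CC[C@@H]2OC(C)(C)[C@@H](OCc3ccccc3)CC[C@@]2(C)[C@@H]1/C=C/[C@H]1[C@]2(C)CC[C@@H](O)C(C)(C)O[C@H]2CC[C@]1(C)O | intermediate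
33 | C18 ketone, C1 and C24 hydroxyls, C7 benzyl ether, C12=C13 | O[C@]1(C)CC[C@@H]2OC(C)(C)[C@@H](OCc3ccccc3)CC[C@@]2(C)[C@@H]1/C=C/[C@H]1[C@]2(C)CCC(=O)C(C)(C)O[C@H]2CC[C@]1(C)O | intermediate
34 | C1, C24 diacetate, C18 ketone, C7 benzyl ether, C12=C13 | CC(=O)O[C@]1(C)CC[C@@H]2OC(C)(C)[C@@H](OCc3ccccc3)CC[C@@]2(C)[C@@H]1/C=C/[C@H]1[C@]2(C)CCC(=O)C(C)(C)O[C@H]2CC[C@]1(C)OC(C)=O | intermediate
35 | CNP0298533.1 | CC(=O)O[C@]1(C)CC[C@@H]2OC(C)(C)[C@@H](O)CC[C@@]2(C)[C@@H]1CC[C@H]1[C@]2(C)CCC(=O)C(C)(C)O[C@H]2CC[C@]1(C)OC(C)=O | target

## Step count and risk

Total: 28 steps. Longest linear sequence: 19 steps (steps 1–4, 6–15, 24–28; the branch through steps 16–23 is equally long).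

**Step 6 (key step).** Most likely failure: competing 1,2-addition or stalled conversion at the crowded, fully substituted β-carbon, and oligomerisation of formaldehyde or double hydroxymethylation during trapping. Loss of selectivity at C11 is less serious, since that centre can be equilibrated at the stage of 13 with K2CO3 in MeOH. Fallback: the coupling is split into two stages. Starting from 7 and 9, the copper-catalysed addition is run with Me3SiCl present, which accelerates the conjugate addition and traps the enolate as the trimethylsilyl enol ether F1. F1 is isolated and hydroxymethylated with aqueous formaldehyde and catalytic Sc(OTf)3 (aqueous Mukaiyama aldol), returning to the route at 12.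

**Step 11 (the same closure recurs in step 19).** Most likely failure: competing 6-exo opening at C7 to a tetrahydropyran, because the six-membered transition state is kinetically favoured although the tertiary carbon is electronically preferred. Fallback: the exo option is removed. Starting from 16, excess Et2Al–TMP (diethylaluminium 2,2,6,6-tetramethylpiperidide) isomerises the epoxide to the allylic alcohol, tetraol F2, which keeps the C7 carbinol and carries an isopropenyl group. Hg(OCOCF3)2 then effects intramolecular Markovnikov alkoxymercuration by the C4 hydroxyl at C6, where the only other mode would be an eight-membered ring, giving the organomercurial F3. NaBH4 in aqueous NaOH turns its CH2Hg group into the second methyl and returns to the route at 17. In the other half this detour would have to be run before the methylenation of step 16.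

**Step 24.** Most likely failure: slow, reversible addition of the hindered sulfonyl carbanion to the α-branched aldehyde, with proton transfer or self-condensation of the sulfone taking over on warming. Fallback: the stepwise Julia sequence. Starting from 21 and 29, LiN(SiMe3)2 at −78 °C gives a persistent lithium alkoxide adduct that is trapped in the flask with benzoyl chloride as the β-benzoyloxy sulfone F4. Reductive elimination with SmI2 in THF–HMPA then returns to the route at 31.

**Step 27.** Most likely failure: ionisation and dehydration of the axial tertiary carbinol at C1 under Lewis acid, or incomplete acylation because of 1,3-diaxial shielding by the C10 methyl. Fallback: anionic acylation. Starting from 33, excess KN(SiMe3)2 and Ac2O convert both tertiary alkoxides into acetates and the C18 enolate into its enol acetate, giving the enol acetate diacetate F5. K2CO3 in MeOH at 0 °C then cleaves only the enol ester and returns to the route at 34.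

## Further compounds

F1 | step 6 | trimethylsilyl enol ether of the conjugate adduct: (3S,4S)-4-(tert-butyldimethylsilyloxy)-3-methyl-3-(4-methylpent-3-en-1-yl)-1-(trimethylsilyloxy)cyclohex-1-ene | C[Si](C)(C)OC1=C[C@](C)(CCC=C(C)C)[C@@H](O[Si](C)(C)C(C)(C)C)CC1
F2 | step 11 | allylic alcohol tetraol: (1R,2R,3S,4S)-3-[(3S)-3-hydroxy-4-methylpent-4-en-1-yl]-2-(hydroxymethyl)-1,3-dimethylcyclohexane-1,4-diol | C[C@@]1(O)CC[C@H](O)[C@@](C)(CC[C@H](O)C(C)=C)[C@@H]1CO
F3 | step 11 | organomercurial: rings A/B triol with C6 bearing CH2HgOCOCF3 in place of one methyl (mixture at C6) | C[C@@]1(O)CC[C@@H]2OC(C)(C[Hg]OC(=O)C(F)(F)F)[C@@H](O)CC[C@@]2(C)[C@@H]1CO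
F4 | step 24 | β-benzoyloxy sulfone (C12 tetrazolylsulfonyl, C13 benzoate; mixture at C12 and C13) | CC[Si](CC)(CC)O[C@]1(C)CC[C@@H]2OC(C)(C)[C@@H](OCc3ccccc3)CC[C@@]2(C)[C@@H]1C(S(=O)(=O)C1=NN=NN1c1ccccc1)C(OC(=O)c1ccccc1)[C@H]1[C@]2(C)CC[C@@H](O[Si](CC)(CC)CC)C(C)(C)O[C@H]2CC[C@]1(C)O[Si](CC)(CC)CC
F5 | step 27 | enol acetate diacetate (C17=C18 enol acetate, C1 and C24 acetates, C7 benzyl ether, C12=C13) | CC(=O)O[C@]1(C)CC[C@@H]2OC(C)(C)[C@@H](OCc3ccccc3)CC[C@@]2(C)[C@@H]1/C=C/[C@H]1[C@]2(C)CC=C(OC(C)=O)C(C)(C)O[C@H]2CC[C@]1(C)OC(C)=O
A1 | alternative 1 | 5-alkenyl-2,2-dimethylfuran-3(2H)-one with C1 dioxolane and C11 benzyloxymethyl | CC1(C)OC(CCC2(OCCO2)[C@@H](COCc2ccccc2)C(C)=C)=CC1=O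
A2 | alternative 1 | cyclobutane photoadduct holding ring B and all atoms of ring A | CC1(C)O[C@@]23CCC4(OCCO4)[C@@H](COCc4ccccc4)[C@]2(C)C[C@H]3C1=O
A3 | alternative 2 | diepoxy (Z)-allylsilane ((S)-terminal and (S,S)-internal epoxide, benzyl ether) | CC1(C)O[C@H]1CC[C@]1(C)O[C@H]1CC/C(C[Si](C)(C)C)=C/COCc1ccccc1
A4 | alternative 2 | rings A/B with C1 exocyclic methylene, free C7 carbinol, C12 benzyl ether | C=C1CC[C@@H]2OC(C)(C)[C@@H](O)CC[C@@]2(C)[C@@H]1COCc1ccccc1
A5 | alternative 3 | trans-fused 2,2-dimethylpyran-3-one with C24 acetate and C13 benzyl ether | CC(=O)O[C@@]1(C)CC[C@@H]2OC(C)(C)C(=O)C[C@@]2(C)[C@@H]1COCc1ccccc1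
A6 | alternative 3 | keto half (rings C and D) with C13 benzyl ether | CC(=O)O[C@@]1(C)CC[C@@H]2OC(C)(C)C(=O)CC[C@@]2(C)[C@@H]1COCc1ccccc1
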